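Positions are numbered as in indolo[2,3-a]carbazole: C1–C4, C4a, C4b, C4c, C5, C6, C6a, C6b, C7–C10, C10a, N11, C11a, C11b, N12, C12a.

## The problem

Borregomycin E (16) is a flat, fully aromatic pentacycle in which two 6-chloroindole units are fused through their C2 and C3 atoms onto a central benzene ring (C4c, C5, C6, C6a, C11a, C11b). That ring is hexasubstituted and carries methoxy groups on C5 and C6. There is no stereocentre, so nothing has to be controlled in three dimensions. The only geometric element on the way is the configuration of any alkene that becomes part of the central ring. The task is one of regiochemistry and oxidation level: C2 of one indole must be joined to C2 of the other (C11a–C11b), C3 of each indole to one oxygenated carbon (C4c–C5 and C6–C6a), and the ring must end aromatic with both oxygens still methylated. The sensitive points are three: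
- the 5,6-dioxygenated ring, which as a free catechol is oxidised to the ortho-quinone;
- the two aryl chlorides, which rule out dissolving metals, halogen–metal exchange reagents and electron-rich zerovalent palladium catalysts late in the route;
- the two indole N–H groups, which are acidic and nucleophilic.

The feature that opens the route is that the central ring divides into a four-carbon diene and a two-carbon partner. The diene is C11a=C6a (the C2=C3 bond of one indole) with the attached C6(OMe)=C5H(OMe) unit. The partner is C11b=C4c, the C2=C3 bond of the second indole. A nitro group on C11b and a bromine on C4c give that partner the right polarity and exactly the two leaving groups that aromatisation requires.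

## Retrosynthesis

**N12–S bond.** Target 16 is taken back to its 12-phenylsulfonyl derivative 15. The sulfonyl group is what makes the dienophile reactive, so it is kept through ring formation and removed last. Only one nitrogen is protected at this stage, so the bay region between N11 and N12 is not overcrowded and a single mild deprotection ends the synthesis.

**C4c–C5 and C11a–C11b (key disconnection).** The central ring of 15 is opened into the 3-(1,2-dimethoxyvinyl)indole 7 and the 3-bromo-2-nitroindole 12. Neighbouring cuts were weighed against this one:
- C5–C6 needs a free catechol after ring closure.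
- C11a–C11b alone needs an external oxidant acting on an electron-rich enediol ether.
- C4c–C5 plus C6–C6a needs a 2,2'-biindole and a two-carbon dielectrophile that arrives at the quinone oxidation level.

The chosen cut pairs the natural nucleophilicity of a 3-vinylindole with a 2-nitroindole of inverted polarity, and it stores the oxidation level in two leaving groups. Both precursors are monoindoles a few steps from the same commercial 6-chloroindole (1). The forward reaction must join C5 to C4c and C11a to C11b and not the reverse, and it must aromatise by loss of HBr and HNO2 without losing methanol.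

**O–CH3 bond of the enol ether.** Diene 7 comes from its N-Boc derivative 6, and 6 from ketone 4 by O-methylation of the potassium enolate 5. The second methoxy group is thus introduced on oxygen, and the double-bond geometry follows from the enolate geometry. The Boc group prevents N-methylation and is removable under basic conditions that the bis-enol ether tolerates. The forward step needs O- over C-alkylation and a single enolate geometry.

**C3–acyl bond.** Ketone 4 is the Boc derivative of the 3-acylindole 3, which is cut at the indole C3–carbonyl bond into 6-chloroindole (1) and methoxyacetyl chloride (2). The acid chloride supplies C5, C6 and the first methoxy group in one commercial reagent. The forward step is a C3-selective acylation of an unprotected indole.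

**C2–N bond of the nitro group.** Nitroindole 12 is traced to the 2-lithioindole 11 and from there to bromide 10. Direct electrophilic nitration cannot place a nitro group on C2, but deprotonation next to the sulfonylated nitrogen can. The forward step needs lithiation at C2 without touching the C3 bromine.

**C3–Br and N1–S bonds.** Bromide 10 comes from sulfonamide 9 by electrophilic bromination, and 9 from 6-chloroindole (1) and benzenesulfonyl chloride (8). Both operations are routine, and both arms start from the same indole.

## Roads not taken

**Alternative 1:** The cut removes both outer benzene rings and both pyrrole rings (C4b–C12a, C1–C2, C3–C4 and their mirror bonds). It leads to tetrayne A2, a veratrole core with two N-ethynyl sulfonamides and two silylalkynes, and two molecules of ethynylboronic ester A3. In the forward direction RhCl(PPh3)3 (monovalent rhodium) would catalyse a double [2+2+2] cyclotrimerisation to the pentacycle A1.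
- Merits: four rings and six C–C bonds are formed in one catalytic operation, and the central ring carries its methoxy groups from the start. In bonds formed per step this road is clearly superior to the chosen plan.
- Weak points: A1 carries boron where chlorine is needed and silicon where hydrogen is needed, so two chlorodeboronations, two protodesilylations and two detosylations must follow. A2 is a congested hexasubstituted benzene with two neighbouring ynamides, and its preparation alone would probably take more steps than the whole chosen route. Each insertion of A3 must place boron meta to silicon, twice, on steric grounds only.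
- Comparison: the chosen plan sets against the elegance of the key step the fact that 6-chloroindole already contains the outer ring, the pyrrole and the chlorine. Only the one ring unique to the target is built.

**Alternative 2:** The cut is made at C2–C3 and C8–C9 of the outer rings. It leads to the benzodipyrrole A5, in which each pyrrole carries a 2,2-dichlorovinyl group and a vinyl group. Heating with a mild base would bring about two disrotatory six-electron electrocyclisations, each followed by loss of HCl, to give the ditosyl indolocarbazole A4.
- Merits: the reaction type is secure, the position of each chlorine is fixed by the dichlorovinyl carbon, and no oxidant is needed. In the reliability of its key step this road is better than the chosen one, whose cycloaddition is without direct precedent.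
- Weak points: A5 must be assembled from a 4,5-dimethoxybenzodipyrrole by four separate alkenyl installations, its vinylpyrrole units are prone to polymerisation, and the cyclisation has to break pyrrole aromaticity twice. Two tosyl groups must then be removed from a crowded bay region.
- Comparison: the chosen plan sets against this the short access to 7 and 12 (four and three routine steps) and a stepwise fallback that starts from the same intermediates.

**Alternative 3:** The cut is the single C5–C6 bond. It leads to the di-Boc dialdehyde A7, available from the symmetric biindole A8 by double formylation and protection. A triazolium-derived N-heterocyclic carbene would effect an intramolecular benzoin reaction, and the acyloin would tautomerise to the aromatic 5,6-diol A6. Double O-methylation and Boc removal would finish the synthesis.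
- Merits: this road uses the mirror symmetry of the target, which the chosen plan ignores. It is redox-neutral and is at least as short as the chosen route. In step economy it is equal or slightly better.
- Weak points: indole-3-carbaldehydes are vinylogous formamides and poor partners in benzoin chemistry. Two Boc groups on neighbouring nitrogens twist the biindole and hold the aldehydes apart, and they must then be forced into a planar bay region in A6. A6 is an electron-rich catechol that air oxidises to the ortho-quinone, most readily under the basic conditions of its methylation, where Boc migration to oxygen is also possible.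
- Comparison: the chosen plan has both oxygens methylated before the ring exists, needs only one nitrogen protecting group in the bay region, and drives the closure by irreversible loss of two leaving groups.

Key step: step 8

## Route

Step 1
Reactants: 1 6-chloro-1H-indole; 2 methoxyacetyl chloride
Product: 3 1-(6-chloro-1H-indol-3-yl)-2-methoxyethan-1-one
Conditions: Et2AlCl, CH2Cl2, 0 °C; then 2, 0 °C to rt
Reagents that add atoms: none
Why: Friedel–Crafts C3-acylation of an N–H indole mediated by Et2AlCl; the aluminium indolide formed with loss of ethane is acylated at C3 without N-acylation or acid-induced oligomerisation, and the 6-chloro substituent does not change the C3 preference.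

Step 2
Reactants: 3 1-(6-chloro-1H-indol-3-yl)-2-methoxyethan-1-one
Product: 4 tert-butyl 6-chloro-3-(2-methoxyacetyl)indole-1-carboxylate
Conditions: Boc2O, DMAP (cat.), MeCN, rt
Reagents that add atoms: di-tert-butyl dicarbonate, CC(C)(C)OC(=O)OC(=O)OC(C)(C)C
Why: DMAP-catalysed N-acylation to the carbamate, fast because the 3-acyl group acidifies the N–H; the Boc group blocks N-methylation in step 3 and, by weakening the vinylogous-amide character of the ketone, eases deprotonation of the α-CH2.

Step 3
Reactants: 4 tert-butyl 6-chloro-3-(2-methoxyacetyl)indole-1-carboxylate
Product: 6 tert-butyl 6-chloro-3-[(Z)-1,2-dimethoxyethenyl]indole-1-carboxylate, via potassium Z-enolate 5 (not isolated)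
Conditions: KN(SiMe3)2, THF/DMPU, −78 °C; then MeOTf, −78 to 0 °C
Reagents that add atoms: methyl trifluoromethanesulfonate, COS(=O)(=O)C(F)(F)F
Why: Enolate O-alkylation; hindered amide bases convert aryl ketones into the Z enolate (enolate oxygen and α-substituent cis, which keeps the α-methoxy group away from the indole ring), and a potassium enolate in a dipolar cosolvent reacts with the hard electrophile MeOTf at oxygen, the carbon being further shielded by its own methoxy group. The cis relation of the two oxygens in 5 becomes the Z geometry of 6.

Step 4
Reactants: 6 tert-butyl 6-chloro-3-[(Z)-1,2-dimethoxyethenyl]indole-1-carboxylate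
Product: 7 6-chloro-3-[(Z)-1,2-dimethoxyethenyl]-1H-indole
Conditions: NaOMe (cat.), MeOH/THF, rt; NaHCO3 work-up, used crude
Reagents that add atoms: none
Why: Methoxide-induced cleavage of an indole N-carbamate (addition to the Boc carbonyl, departure of the indolide, reprotonation by methanol); the medium stays basic throughout, as the acid-labile bis-enol ether requires, and the alkene geometry is untouched.

Step 5
Reactants: 1 6-chloro-1H-indole; 8 benzenesulfonyl chloride
Product: 9 6-chloro-1-(phenylsulfonyl)indole
Conditions: NaH, DMF, 0 °C; then 8, 0 °C to rt
Reagents that add atoms: none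
Why: N-sulfonylation of the sodium indolide, a standard protection; the sulfonyl group later acidifies C2–H for lithiation and makes the nitroindole a competent dienophile.

Step 6
Reactants: 9 6-chloro-1-(phenylsulfonyl)indole
Product: 10 3-bromo-6-chloro-1-(phenylsulfonyl)indole
Conditions: Br2, CH2Cl2, 0 °C to rt
Reagents that add atoms: bromine, BrBr
Why: Electrophilic aromatic bromination; 1-sulfonylindoles are substituted cleanly at C3 by Br2, and the deactivated chlorobenzene ring does not compete.

Step 7
Reactants: 10 3-bromo-6-chloro-1-(phenylsulfonyl)indole
Product: 12 3-bromo-6-chloro-2-nitro-1-(phenylsulfonyl)indole, via 2-lithioindole 11 (not isolated)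
Conditions: LiN(i-Pr)2, THF, −78 °C; then cannulation into N2O4, THF/Et2O, −110 °C
Reagents that add atoms: dinitrogen tetroxide, [O-][N+](=O)[N+](=O)[O-]
Why: Directed C2 deprotonation of a 1-sulfonylindole by a lithium amide (which, unlike an alkyllithium, does not exchange the C3 bromine), followed by electrophilic nitration of the aryllithium with N2O4, the established entry to 2-nitro-1-sulfonylindoles. Inverse addition to excess N2O4 at very low temperature limits electron-transfer side reactions, and 11 is kept at −78 °C so that it neither rearranges nor loses LiBr.

Step 8
Reactants: 7 6-chloro-3-[(Z)-1,2-dimethoxyethenyl]-1H-indole; 12 3-bromo-6-chloro-2-nitro-1-(phenylsulfonyl)indole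
Product: 15 2,9-dichloro-5,6-dimethoxy-12-(phenylsulfonyl)-11H-indolo[2,3-a]carbazole, via bromonitro cycloadduct 13 (not isolated), via bromodihydro intermediate 14 (not isolated)
Conditions: K2CO3 (powdered), PhMe, rt to 90 °C, argon, dark
Reagents that add atoms: none
Why: Proposed new method: diene 7 is a 1-amino-3-alkoxydiene whose HOMO is largest at the terminal CH(OMe) carbon, and 12 is a cyclic β-bromonitroalkene whose LUMO is largest at C3, so the first bond (C5–C4c) should form by polar attack and the nitronate carbon should then close onto the indoleninium carbon (C11a–C11b); the central six-membered ring is thus closed by an asynchronous intermolecular [4+2] cycloaddition or, at the stepwise limit, by a 6-exo-trig Mannich-type closure. The closest known reactions are the thermal Diels–Alder additions of 1-sulfonyl-2-nitro- and -3-nitroindoles to oxygenated dienes, which give carbazoles after loss of HNO2, and the [4+2] additions of 3-vinylindoles to electron-poor alkenes. Adduct 13 should lose HNO2 (nitro group on C11b, hydrogen on C11a) to give enamine 14, whose N11 lone pair then expels the allylic bromide from C4c, and loss of the C5 proton completes the aromatic ring; K2CO3 takes up both acids so that the enol ether of unreacted 7 is not hydrolysed. The four stereocentres of 13 are all destroyed, so endo/exo and facial selectivity are irrelevant. The step needs regioselectivity and the correct eliminations: the nitro group on C2 of 12 fixes the polarity so that C5 joins C4c and not C11b, and because C4c carries bromine and no hydrogen, methanol cannot be eliminated from C5, so both methoxy groups are retained without an external oxidant. The Z geometry of 7 keeps the terminal methoxy group on the outside of the s-cis diene, where it does not hinder the approach of 12. If bromide is lost from the first zwitterion before ring closure, the open-chain 1,2-bis(indolyl)ethene that results can still reach 15 through its cis isomer by six-electron electrocyclisation and loss of HNO2 on further heating.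

Step 9
Reactants: 15 2,9-dichloro-5,6-dimethoxy-12-(phenylsulfonyl)-11H-indolo[2,3-a]carbazole
Product: 16 borregomycin E (2,9-dichloro-5,6-dimethoxy-11,12-dihydroindolo[2,3-a]carbazole)
Conditions: Bu4NF, THF, 65 °C
Reagents that add atoms: none
Why: Fluoride-induced N-desulfonylation of an N-sulfonyl azole (attack at sulfur, departure of the stabilised carbazolide-type anion, aided by relief of bay-region strain next to N11–H); aryl chlorides and aryl methyl ethers are inert to Bu4NF.

## Compound list

1 | 6-chloro-1H-indole | Clc1ccc2cc[nH]c2c1 | starting material
2 | methoxyacetyl chloride | COCC(=O)Cl | starting material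
3 | 1-(6-chloro-1H-indol-3-yl)-2-methoxyethan-1-one | COCC(=O)c1c[nH]c2cc(Cl)ccc12 | intermediate
4 | tert-butyl 6-chloro-3-(2-methoxyacetyl)indole-1-carboxylate | COCC(=O)c1cn(C(=O)OC(C)(C)C)c2cc(Cl)ccc12 | intermediate
5 | potassium (Z)-1-[1-(tert-butoxycarbonyl)-6-chloroindol-3-yl]-2-methoxyethen-1-olate (formed in the flask) | CO/C=C(\[O-])c1cn(C(=O)OC(C)(C)C)c2cc(Cl)ccc12.[K+] | intermediate
6 | tert-butyl 6-chloro-3-[(Z)-1,2-dimethoxyethenyl]indole-1-carboxylate | CO/C=C(\OC)c1cn(C(=O)OC(C)(C)C)c2cc(Cl)ccc12 | intermediate
7 | 6-chloro-3-[(Z)-1,2-dimethoxyethenyl]-1H-indole | CO/C=C(\OC)c1c[nH]c2cc(Cl)ccc12 | intermediate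
8 | benzenesulfonyl chloride | O=S(=O)(Cl)c1ccccc1 | starting material
9 | 6-chloro-1-(phenylsulfonyl)indole | Clc1ccc2ccn(S(=O)(=O)c3ccccc3)c2c1 | intermediate
10 | 3-bromo-6-chloro-1-(phenylsulfonyl)indole | Clc1ccc2c(Br)cn(S(=O)(=O)c3ccccc3)c2c1 | intermediate
11 | 3-bromo-6-chloro-2-lithio-1-(phenylsulfonyl)indole (formed in the flask) | [Li]c1c(Br)c2ccc(Cl)cc2n1S(=O)(=O)c1ccccc1 | intermediate
12 | 3-bromo-6-chloro-2-nitro-1-(phenylsulfonyl)indole | O=[N+]([O-])c1c(Br)c2ccc(Cl)cc2n1S(=O)(=O)c1ccccc1 | intermediate
13 | 4c-bromo-2,9-dichloro-5,6-dimethoxy-11b-nitro-12-(phenylsulfonyl)-4c,5,11,11a,11b,12-hexahydroindolo[2,3-a]carbazole (formed in the flask, mixture of diastereomers, all stereocentres later destroyed) | COC1C(OC)=C2c3ccc(Cl)cc3NC2C2([N+](=O)[O-])N(S(=O)(=O)c3ccccc3)c3cc(Cl)ccc3C12Br | intermediate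
14 | 4c-bromo-2,9-dichloro-5,6-dimethoxy-12-(phenylsulfonyl)-4c,5,11,12-tetrahydroindolo[2,3-a]carbazole (formed in the flask, mixture of stereoisomers) | COC1C(OC)=C2c3ccc(Cl)cc3NC2=C2N(S(=O)(=O)c3ccccc3)c3cc(Cl)ccc3C12Br | intermediate
15 | 2,9-dichloro-5,6-dimethoxy-12-(phenylsulfonyl)-11H-indolo[2,3-a]carbazole | COc1c(OC)c2c3ccc(Cl)cc3[nH]c2c2n(S(=O)(=O)c3ccccc3)c3cc(Cl)ccc3c12 | intermediate
16 | borregomycin E (2,9-dichloro-5,6-dimethoxy-11,12-dihydroindolo[2,3-a]carbazole) | COc1c(OC)c2c3ccc(Cl)cc3[nH]c2c2[nH]c3cc(Cl)ccc3c12 | target

## Step count and risks

Total step count: 9. Longest linear sequence: 6 steps (steps 1, 2, 3, 4, 8, 9); the dienophile arm (steps 5, 6, 7) joins at step 8.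

**Step 8 (key step; the one step that goes beyond known chemistry).** Three processes are the most likely to go wrong:
- acid-triggered hydrolysis or self-addition of the electron-rich diene before it meets the dienophile;
- after the first C–C bond, loss of bromide by addition–elimination in place of ring closure, which stalls the sequence at an open-chain bis(indolyl)ethene;
- closure of the zwitterion through a nitronate oxygen (hetero-Diels–Alder mode) in place of carbon.

Transfer of bromine to the diene and aza-addition through the free N–H are further possibilities. The fallback forms the same two bonds one after the other by known reactions. It sets out from ketone 4 and bromide 10. Palladium-catalysed α-arylation of the ketone (Pd(OAc)2, Xantphos, K3PO4, PhMe, 80 °C; the C–Br bond reacts ahead of the aryl chlorides) makes the C5–C4c bond and gives tert-butyl 6-chloro-3-{2-[6-chloro-1-(phenylsulfonyl)indol-3-yl]-2-methoxyacetyl}indole-1-carboxylate F1. O-Methylation of its potassium enolate as in step 3 gives tert-butyl 6-chloro-3-{2-[6-chloro-1-(phenylsulfonyl)indol-3-yl]-1,2-dimethoxyethenyl}indole-1-carboxylate F2; either alkene geometry serves, because irradiation interconverts them. Oxidative stilbene-type photocyclisation (hν, I2, methyloxirane, PhMe) closes C11a–C11b and gives tert-butyl 2,9-dichloro-5,6-dimethoxy-12-(phenylsulfonyl)indolo[2,3-a]carbazole-11-carboxylate F3. Trifluoroacetic acid in CH2Cl2 removes the Boc group and the route is rejoined at 15.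

**Step 7.** Electron transfer from the aryllithium to N2O4 may lead to protonated or dimeric material in place of nitration, and warming of the 3-bromo-2-lithio species may cause halogen migration or loss of LiBr. Fallback: from 10, deprotonation with LiN(i-Pr)2 and quenching with I2 gives 3-bromo-6-chloro-2-iodo-1-(phenylsulfonyl)indole F4. Ipso substitution of the activated 2-iodide with AgNO2 (aqueous acetone, 60 °C), a known route to N-protected 2-nitroindoles, returns to 12.

**Step 3.** C-Methylation may compete with O-methylation, the enolate geometry may be incomplete, or the base may attack the Boc group. Fallback: the enol ether is introduced as a preformed unit. From 1, iodination (I2, KOH, DMF) and Boc protection give tert-butyl 6-chloro-3-iodoindole-1-carboxylate F5. (Z)-1,2-Dimethoxyethene F6 is lithiated with t-BuLi (THF, −78 °C) and stannylated with Bu3SnCl to give tributyl[(E)-1,2-dimethoxyethenyl]stannane F7, in which the two methoxy groups are still cis. Stille coupling of F5 with F7 (Pd(PPh3)4, CuI, CsF, DMF, 45 °C) proceeds with retention at the alkene and reaches 6.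

**Step 4.** The bis-enol ether may be protonated during methanolysis or work-up and revert to ketone 3, or Boc cleavage from the now electron-rich indole may be slow. Fallback: a silyl group replaces Boc. From 3, NaH and i-Pr3SiCl give 1-[6-chloro-1-(triisopropylsilyl)indol-3-yl]-2-methoxyethan-1-one F8. Enolate O-methylation as in step 3 gives 6-chloro-3-[(Z)-1,2-dimethoxyethenyl]-1-(triisopropylsilyl)indole F9. Bu4NF in THF at 0 °C cleaves the N–Si bond within minutes under non-acidic conditions and returns to 7.

## Further compounds

F1 | step 8 | tert-butyl 6-chloro-3-{2-[6-chloro-1-(phenylsulfonyl)indol-3-yl]-2-methoxyacetyl}indole-1-carboxylate (racemic) | COC(C(=O)c1cn(C(=O)OC(C)(C)C)c2cc(Cl)ccc12)c1cn(S(=O)(=O)c2ccccc2)c2cc(Cl)ccc12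
F2 | step 8 | tert-butyl 6-chloro-3-{2-[6-chloro-1-(phenylsulfonyl)indol-3-yl]-1,2-dimethoxyethenyl}indole-1-carboxylate (E/Z mixture) | COC(=C(OC)c1cn(S(=O)(=O)c2ccccc2)c2cc(Cl)ccc12)c1cn(C(=O)OC(C)(C)C)c2cc(Cl)ccc12
F3 | step 8 | tert-butyl 2,9-dichloro-5,6-dimethoxy-12-(phenylsulfonyl)indolo[2,3-a]carbazole-11-carboxylate | COc1c(OC)c2c3ccc(Cl)cc3n(C(=O)OC(C)(C)C)c2c2n(S(=O)(=O)c3ccccc3)c3cc(Cl)ccc3c12
F4 | step 7 | 3-bromo-6-chloro-2-iodo-1-(phenylsulfonyl)indole | Ic1c(Br)c2ccc(Cl)cc2n1S(=O)(=O)c1ccccc1
F5 | step 3 | tert-butyl 6-chloro-3-iodoindole-1-carboxylate | CC(C)(C)OC(=O)n1cc(I)c2ccc(Cl)cc21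
F6 | step 3 | (Z)-1,2-dimethoxyethene | CO/C=C\OC
F7 | step 3 | tributyl[(E)-1,2-dimethoxyethenyl]stannane (methoxy groups cis) | CO/C=C(\OC)[Sn](CCCC)(CCCC)CCCC
F8 | step 4 | 1-[6-chloro-1-(triisopropylsilyl)indol-3-yl]-2-methoxyethan-1-one | COCC(=O)c1cn([Si](C(C)C)(C(C)C)C(C)C)c2cc(Cl)ccc12
F9 | step 4 | 6-chloro-3-[(Z)-1,2-dimethoxyethenyl]-1-(triisopropylsilyl)indole | CO/C=C(\OC)c1cn([Si](C(C)C)(C(C)C)C(C)C)c2cc(Cl)ccc12
A1 | alternative 1 | 5,6-dimethoxy-2,9-bis(pinacolboryl)-11,12-ditosyl-4,7-bis(trimethylsilyl)indolo[2,3-a]carbazole | COc1c(OC)c2c3c([Si](C)(C)C)cc(B4OC(C)(C)C(C)(C)O4)cc3n(S(=O)(=O)c3ccc(C)cc3)c2c2n(S(=O)(=O)c3ccc(C)cc3)c3cc(B4OC(C)(C)C(C)(C)O4)cc([Si](C)(C)C)c3c12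
A2 | alternative 1 | N,N'-[4,5-dimethoxy-3,6-bis(trimethylsilylethynyl)-1,2-phenylene]bis(N-ethynyl-4-methylbenzenesulfonamide) | COc1c(OC)c(C#C[Si](C)(C)C)c(N(C#C)S(=O)(=O)c2ccc(C)cc2)c(N(C#C)S(=O)(=O)c2ccc(C)cc2)c1C#C[Si](C)(C)C
A3 | alternative 1 | 2-ethynyl-4,4,5,5-tetramethyl-1,3,2-dioxaborolane | C#CB1OC(C)(C)C(C)(C)O1
A4 | alternative 2 | 2,9-dichloro-5,6-dimethoxy-11,12-ditosylindolo[2,3-a]carbazole | COc1c(OC)c2c3ccc(Cl)cc3n(S(=O)(=O)c3ccc(C)cc3)c2c2n(S(=O)(=O)c3ccc(C)cc3)c3cc(Cl)ccc3c12
A5 | alternative 2 | 2,7-bis(2,2-dichloroethenyl)-3,6-diethenyl-4,5-dimethoxy-1,8-ditosyl-1,8-dihydrobenzo[2,1-b:3,4-b']dipyrrole | COc1c(OC)c2c(C=C)c(C=C(Cl)Cl)n(S(=O)(=O)c3ccc(C)cc3)c2c2n(S(=O)(=O)c3ccc(C)cc3)c(C=C(Cl)Cl)c(C=C)c12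
A6 | alternative 3 | di-tert-butyl 2,9-dichloro-5,6-dihydroxyindolo[2,3-a]carbazole-11,12-dicarboxylate | CC(C)(C)OC(=O)n1c2cc(Cl)ccc2c2c(O)c(O)c3c4ccc(Cl)cc4n(C(=O)OC(C)(C)C)c3c21
A7 | alternative 3 | di-tert-butyl 6,6'-dichloro-3,3'-diformyl-[2,2'-biindole]-1,1'-dicarboxylate | O=Cc1c(-c2c(C=O)c3ccc(Cl)cc3n2C(=O)OC(C)(C)C)n(C(=O)OC(C)(C)C)c2cc(Cl)ccc12
A8 | alternative 3 | 6,6'-dichloro-1H,1'H-2,2'-biindole | Clc1ccc2cc(-c3cc4ccc(Cl)cc4[nH]3)[nH]c2c1
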